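Ring A is built last. Its contiguous array C5(OH), C6(prenyl), C7(OMe), C8(H) corresponds to a ketene carbonyl carbon, the two carbons of a prenylated 1-methoxyalkyne and a former diazo carbon. The C4a=C8a bond it shares with ring C is the C3=C2 enol ether bond of a 4-pyranone. One photochemical operation (Wolff rearrangement, [2+2] cycloaddition, four-electron opening, six-electron closure) forges C5–C6, C7–C8 and C5–C4a and fixes the whole pattern without regioisomers. The precursor is a 2-diazoacetyl-5-aryl-4-pyranone. It is made from kojic acid by triflation of the enolic OH, Suzuki arylation at the future C3, oxidation of the hydroxymethyl arm and acylation of diazomethane.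

Key step: step 7

Remark: monocyclic intermediates are numbered as 4-pyranones (O1, C2 to C6), bicyclic ones and the target as isoflavones. Pyranone C2, C3, C5 and C6 become isoflavone C8a, C4a, C3 and C2. The hydroxymethyl group of kojic acid is carried unprotected.

Step 1
Reactants: 1 kojic acid (5-hydroxy-2-(hydroxymethyl)-4H-pyran-4-one)
Product: 2 6-(hydroxymethyl)-4-oxo-4H-pyran-3-yl trifluoromethanesulfonate
Conditions: PhNTf2 (1.05 equiv), Et3N (1.2 equiv), DMF, 0 °C to rt
Reagents that add atoms: N-phenylbis(trifluoromethanesulfonimide) O=S(=O)(N(c1ccccc1)S(=O)(=O)C(F)(F)F)C(F)(F)F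
Why: Chemoselective O-triflation by sulfonyl transfer, in which Et3N ionises only the enolic 5-OH (far more acidic than the primary alcohol) and the mild donor PhNTf2 reacts with that oxyanion but not with a neutral alcohol, so the hydroxymethyl arm needs no protecting group.

Step 2
Reactants: 3 4-hydroxyphenylboronic acid pinacol ester
Product: 4 4-(triisopropylsilyloxy)phenylboronic acid pinacol ester
Conditions: TIPSCl (1.1 equiv), imidazole (2.2 equiv), CH2Cl2, rt
Reagents that add atoms: triisopropylsilyl chloride CC(C)[Si](Cl)(C(C)C)C(C)C
Why: Imidazole-promoted silyl ether formation on a phenol, with the bulky group chosen because it should resist the basic coupling medium, acid chloride formation, diazomethane and ketenes yet fall to fluoride at the end.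

Step 3
Reactants: 2 6-(hydroxymethyl)-4-oxo-4H-pyran-3-yl trifluoromethanesulfonate; 4 4-(triisopropylsilyloxy)phenylboronic acid pinacol ester
Product: 5 2-(hydroxymethyl)-5-[4-(triisopropylsilyloxy)phenyl]-4H-pyran-4-one
Conditions: Pd(dppf)Cl2 (3 mol %), K3PO4 (2 equiv), 1,4-dioxane/H2O (20:1), degassed, 70 °C
Reagents that add atoms: none
Why: Suzuki–Miyaura coupling, in which the electron-poor enol triflate next to the carbonyl adds readily to the zerovalent palladium formed in situ from the divalent precatalyst, and K3PO4 with little water activates the boronate without hydrolysing the triflate, opening the pyranone or stripping the hindered aryl silyl ether.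

Step 4
Reactants: 5 2-(hydroxymethyl)-5-[4-(triisopropylsilyloxy)phenyl]-4H-pyran-4-one
Product: 6 4-oxo-5-[4-(triisopropylsilyloxy)phenyl]-4H-pyran-2-carboxylic acid
Conditions: TEMPO (0.2 equiv), PhI(OAc)2 (2.2 equiv), MeCN/H2O (1:1), rt
Reagents that add atoms: water O
Why: TEMPO-catalysed oxoammonium oxidation, which takes the primary alcohol to an electron-poor aldehyde whose hydrate is oxidised on to the acid in the same flask, under mildly acidic conditions that an aryl triisopropylsilyl ether and a 4-pyranone tolerate.

Step 5
Reactants: 6 4-oxo-5-[4-(triisopropylsilyloxy)phenyl]-4H-pyran-2-carboxylic acid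
Product: 8 2-(2-diazoacetyl)-5-[4-(triisopropylsilyloxy)phenyl]-4H-pyran-4-one, via acid chloride 7 (not isolated)
Conditions: (COCl)2 (1.2 equiv), DMF (cat.), CH2Cl2, 0 °C to rt, evaporate; then add slowly to CH2N2 (3 equiv), Et2O/THF, −10 to 0 °C, dim light
Reagents that add atoms: diazomethane C=[N+]=[N-]; oxalyl chloride O=C(Cl)C(=O)Cl (supplies the chlorine of 7 only)
Why: Acylation of diazomethane by an acid chloride (first stage of the Arndt–Eistert sequence), in which adding 7 to cold excess diazomethane lets a second equivalent take up HCl so that no chloromethyl ketone forms, and the short contact time limits dipolar cycloaddition to the pyranone.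

Step 6
Reactants: 9 chloroacetaldehyde dimethyl acetal; 10 prenyl bromide (1-bromo-3-methylbut-2-ene)
Product: 12 1-methoxy-5-methylhex-4-en-1-yne, via sodium methoxyacetylide 11 (not isolated)
Conditions: NaNH2 (3.0 equiv), liq. NH3, −33 °C; then 10 (1.1 equiv), −60 to −33 °C; evaporate NH3, pentane/cold water, distil under reduced pressure over K2CO3, use fresh
Reagents that add atoms: sodium amide [Na+].[NH2-] (supplies the sodium of 11 only)
Why: Double β-elimination (MeOH, then HCl) and deprotonation by three equivalents of amide give the alkoxyacetylide, which is alkylated by direct SN2 attack at the primary carbon of 10 in the classical one-pot route to 1-alkoxy-1-alkynes, while exact base stoichiometry and low temperature guard the skipped enyne against isomerisation and ammonia competes little for the allylic bromide.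

Step 7
Reactants: 8 2-(2-diazoacetyl)-5-[4-(triisopropylsilyloxy)phenyl]-4H-pyran-4-one; 12 1-methoxy-5-methylhex-4-en-1-yne
Product: 17 4'-O-triisopropylsilyl gancaonin G, via pyranonylketene 13 (not isolated), via cyclobutenone 14 (not isolated), via dienylketene 15 (not isolated), via cyclohexadienone 16 (not isolated)
Conditions: 12 (2.5 equiv), degassed ClCH2CH2Cl (0.02 M), 365–405 nm LED, Pyrex, 20 °C, until the diazo IR band has gone; then 80 °C in the dark
Reagents that add atoms: none
Why: Proposed new method: excitation of 8 releases N2 with a 1,2-shift of the pyranonyl group to the former diazo carbon (Wolff rearrangement), and the resulting ketene 13 is intercepted at its C=C bond by ynol ether 12 in a [2+2] cycloaddition that gives cyclobutenone 14. Reversible four-electron electrocyclic opening of 14 (light or 80 °C) gives dienylketene 15, whose terminal π bond is the pyranone C2=C3 bond, so ring A closes as a six-membered carbocycle by six-electron electrocyclization of the ketene carbon onto pyranone C3 (C5–C4a bond), and enolization of dienone 16 gives the phenol. The closest known reaction type is the second-generation Danheiser benzannulation of aryl, heteroaryl and alkenyl α-diazoketones with alkoxy- or siloxyalkynes, where a 4-pyranon-2-yl diazoketone has not served as ketene source; because this ring is barely aromatic and C3 is both the donor-activated carbon of the ring enol ether and the bearer of the hydrogen lost on aromatization, the closure is expected to be about as facile as with simple vinyl diazoketones. The [2+2] event must be regioselective, and the donor oxygen of 12 sees to that: it makes the carbon holding the prenyl chain the nucleophilic terminus, which attacks the ketene C=O carbon, so the chain is flanked by 5-OH and 7-OMe, while C3 is the sole position open to ring closure and an 8-prenyl isomer is excluded. Chemoselectivity rests on the ynol ether being far more nucleophilic than the trisubstituted prenyl alkene, on irradiating above 360 nm where the diazoketone still absorbs but the strong pyranone band does not, and on the new 5-OH being held in a hydrogen bond to the C4 carbonyl so that it does not capture ketene. The sp3 centres of 14 and 16 are racemic and transient and disappear on aromatization, so the step sets no stereocentre.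

Step 8
Reactants: 17 4'-O-triisopropylsilyl gancaonin G
Product: 18 gancaonin G
Conditions: Bu4NF (1.1 equiv), AcOH (1.2 equiv), THF, 0 °C; pH 7 phosphate work-up
Reagents that add atoms: none
Why: Fluoride-induced cleavage of the aryl silyl ether, buffered with acetic acid so that basic attack on ring C is avoided, and worked up at neutral pH so that no acid-catalysed chroman formation between 5-OH and the prenyl alkene sets in.

Compound list
1 | kojic acid, 5-hydroxy-2-(hydroxymethyl)-4H-pyran-4-one | OCc1cc(=O)c(O)co1 | starting material
2 | 6-(hydroxymethyl)-4-oxo-4H-pyran-3-yl trifluoromethanesulfonate | OCc1cc(=O)c(OS(=O)(=O)C(F)(F)F)co1 | intermediate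
3 | 4-hydroxyphenylboronic acid pinacol ester | CC1(C)OB(c2ccc(O)cc2)OC1(C)C | starting material
4 | 4-(triisopropylsilyloxy)phenylboronic acid pinacol ester | CC(C)[Si](Oc1ccc(B2OC(C)(C)C(C)(C)O2)cc1)(C(C)C)C(C)C | intermediate
5 | 2-(hydroxymethyl)-5-[4-(triisopropylsilyloxy)phenyl]-4H-pyran-4-one | OCc1cc(=O)c(-c2ccc(O[Si](C(C)C)(C(C)C)C(C)C)cc2)co1 | intermediate
6 | 4-oxo-5-[4-(triisopropylsilyloxy)phenyl]-4H-pyran-2-carboxylic acid | OC(=O)c1cc(=O)c(-c2ccc(O[Si](C(C)C)(C(C)C)C(C)C)cc2)co1 | intermediate
7 | 4-oxo-5-[4-(triisopropylsilyloxy)phenyl]-4H-pyran-2-carbonyl chloride | ClC(=O)c1cc(=O)c(-c2ccc(O[Si](C(C)C)(C(C)C)C(C)C)cc2)co1 | intermediate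
8 | 2-(2-diazoacetyl)-5-[4-(triisopropylsilyloxy)phenyl]-4H-pyran-4-one | [N-]=[N+]=CC(=O)c1cc(=O)c(-c2ccc(O[Si](C(C)C)(C(C)C)C(C)C)cc2)co1 | intermediate
9 | chloroacetaldehyde dimethyl acetal | COC(CCl)OC | starting material
10 | prenyl bromide, 1-bromo-3-methylbut-2-ene | CC(C)=CCBr | starting material
11 | sodium methoxyacetylide | [Na+].[C-]#COC | intermediate
12 | 1-methoxy-5-methylhex-4-en-1-yne | COC#CCC=C(C)C | intermediate
13 | {4-oxo-5-[4-(triisopropylsilyloxy)phenyl]-4H-pyran-2-yl}ketene | O=C=Cc1cc(=O)c(-c2ccc(O[Si](C(C)C)(C(C)C)C(C)C)cc2)co1 | intermediate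
14 | 3-methoxy-2-(3-methylbut-2-enyl)-4-{4-oxo-5-[4-(triisopropylsilyloxy)phenyl]-4H-pyran-2-yl}cyclobut-2-en-1-one (racemic) | O=C1C(CC=C(C)C)=C(OC)C1c1cc(=O)c(-c2ccc(O[Si](C(C)C)(C(C)C)C(C)C)cc2)co1 | intermediate
15 | (3E)-3-methoxy-2-(3-methylbut-2-enyl)-4-{4-oxo-5-[4-(triisopropylsilyloxy)phenyl]-4H-pyran-2-yl}buta-1,3-dien-1-one (pyranonyl group cis to the ketene-bearing carbon) | O=C=C(CC=C(C)C)/C(OC)=C\c1cc(=O)c(-c2ccc(O[Si](C(C)C)(C(C)C)C(C)C)cc2)co1 | intermediate
16 | 7-methoxy-6-(3-methylbut-2-enyl)-3-[4-(triisopropylsilyloxy)phenyl]-4aH-chromene-4,5-dione (racemic) | O=C1C(CC=C(C)C)=C(OC)C=C2OC=C(c3ccc(O[Si](C(C)C)(C(C)C)C(C)C)cc3)C(=O)C12 | intermediate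
17 | 4'-O-triisopropylsilyl gancaonin G, 5-hydroxy-7-methoxy-6-(3-methylbut-2-enyl)-3-[4-(triisopropylsilyloxy)phenyl]-4H-chromen-4-one | COc1cc2occ(-c3ccc(O[Si](C(C)C)(C(C)C)C(C)C)cc3)c(=O)c2c(O)c1CC=C(C)C | intermediate
18 | gancaonin G, 5-hydroxy-3-(4-hydroxyphenyl)-7-methoxy-6-(3-methylbut-2-enyl)-4H-chromen-4-one | COc1cc2occ(-c3ccc(O)cc3)c(=O)c2c(O)c1CC=C(C)C | target

Total step count: 8 (the crude acid chloride is made and consumed within step 5).
Longest linear sequence: 6 (steps 1, 3, 4, 5, 7, 8).

Steps most likely to fail

1. Step 7 (Proposed new method).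
- What may go wrong: photodegradation of the pyranone chromophore, dimerisation of the electron-poor ketene before it meets the alkyne, or stalling after the cycloaddition because the six-electron closure has to disturb the pyranone conjugation.
- Fallback: it gives up the late construction of ring A and uses established isoflavone chemistry. It sets out from boronate 4 and rejoins the route at 17. Bought 2'-hydroxy-4',6'-dimethoxyacetophenone is heated with DMF dimethyl acetal to give the enaminone (E)-3-(dimethylamino)-1-(2-hydroxy-4,6-dimethoxyphenyl)prop-2-en-1-one F1, which iodine in MeOH should cyclise to 3-iodo-5,7-dimethoxychromone F2. BCl3 in CH2Cl2 at low temperature removes only the methyl ether that can chelate to the C4 carbonyl and should give 5-hydroxy-3-iodo-7-methoxychromone F3. Suzuki coupling of this iodide with 4 under the conditions of step 3 should give 4'-O-triisopropylsilyl prunetin F4. Iodination ortho to the free 5-OH with BnMe3N·ICl2 and CaCO3 in CH2Cl2/MeOH should give 6-iodo-4'-O-triisopropylsilyl prunetin F5. Stille coupling with tributyl(3-methylbut-2-enyl)stannane (Pd(PPh3)4, DMF) should then place the prenyl group on C6 and deliver 17.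

2. Step 5.
- What may go wrong: 1,3-dipolar cycloaddition of diazomethane to the C2=C3 bond, which is flanked by two carbonyl groups once the acyl group is in place, and capture of the diazoketone by HCl.
- Fallback: it never exposes the pyranone to a diazoalkane. It sets out from acid 6, which is taken to acid chloride 7 as before, and returns at 8. Addition of 7 to (isocyanoimino)triphenylphosphorane in CH2Cl2 followed by water should give the α-keto hydrazonoyl chloride F6. Et3N then removes HCl, and the nitrile imine so formed tautomerises to diazoketone 8.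

3. Step 6.
- What may go wrong: base-induced migration of the skipped enyne into conjugation, consumption of the allylic bromide by ammonia or methoxide, and loss of the volatile, acid-sensitive product on isolation.
- Fallback: it changes the source of the acetylide. It sets out from prenyl bromide 10 and returns at 12. Bought trichloroethylene and KOMe (from KH and MeOH in THF) should give (E)-1,2-dichloro-1-methoxyethene F7. Two equivalents of n-BuLi at −78 °C convert it, by elimination and chlorine–lithium exchange, into lithium methoxyacetylide F8, free of amide, ammonia and methoxide. Bromide 10 is then added with DMPU at −78 to 0 °C to give 12.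

Further compounds
F1 | step 7 | (E)-3-(dimethylamino)-1-(2-hydroxy-4,6-dimethoxyphenyl)prop-2-en-1-one | CN(C)/C=C/C(=O)c1c(O)cc(OC)cc1OC
F2 | step 7 | 3-iodo-5,7-dimethoxy-4H-chromen-4-one | COc1cc(OC)c2c(=O)c(I)coc2c1
F3 | step 7 | 5-hydroxy-3-iodo-7-methoxy-4H-chromen-4-one | COc1cc(O)c2c(=O)c(I)coc2c1
F4 | step 7 | 4'-O-triisopropylsilyl prunetin, 5-hydroxy-7-methoxy-3-[4-(triisopropylsilyloxy)phenyl]-4H-chromen-4-one | COc1cc(O)c2c(=O)c(-c3ccc(O[Si](C(C)C)(C(C)C)C(C)C)cc3)coc2c1
F5 | step 7 | 6-iodo-4'-O-triisopropylsilyl prunetin | COc1cc2occ(-c3ccc(O[Si](C(C)C)(C(C)C)C(C)C)cc3)c(=O)c2c(O)c1I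
F6 | step 5 | (Z)-2-oxo-2-{4-oxo-5-[4-(triisopropylsilyloxy)phenyl]-4H-pyran-2-yl}ethanehydrazonoyl chloride | N/N=C(Cl)/C(=O)c1cc(=O)c(-c2ccc(O[Si](C(C)C)(C(C)C)C(C)C)cc2)co1
F7 | step 6 | (E)-1,2-dichloro-1-methoxyethene | CO/C(Cl)=C\Cl
F8 | step 6 | lithium methoxyacetylide | [Li+].[C-]#COC
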